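At early times you see Q arrive late in both earlier runs: in the autumn run, the line through the readings at 20.0 s and 30.0 s meets zero near 7.86 s. Now turn the settings one at a time, by hand and in logarithms.

all flasks: X 0.20 M
- autumn: D 0.27 M; run made earlier
- noon: D 0.60 M; run made earlier
- flask: D 0.400 M; time 2.5 min; volume of the second phase over the first 0.50

| run | time / s | Q / % | X / % |
|---|---|---|---|
| autumn | 10.0 | 1.1 | 98.7 |
| autumn | 20.0 | 3.4 | 97.6 |
| autumn | 30.0 | 6.2 | 94.1 |
| autumn | 50.0 | 12.2 | 87.7 |
| autumn | 60.0 | 14.4 | 85.8 |
| autumn | 90.0 | 20.7 | 78.5 |
| noon | 10.0 | 1.8 | 97.2 |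
| noon | 12.0 | 2.7 | 96.7 |
| noon | 20.0 | 7.1 | 92.9 |
| noon | 30.0 | 12.0 | 87.5 |
| noon | 50.0 | 22.2 | 77.7 |
| noon | 90.0 | 34.2 | 64.2 |

(each reading ± 0.3 percentage points)

- in the second phase: D; everything else is in the first
- charges count per volume of the first phase; a concentration in a rate is the amount of a species over the volume of its own phase; every rate counts per litre of the first phase
- the numbers in the tables scatter with a standard deviation of 0.3 percentage points
- the earlier runs hold the two phases in the same ratio of volumes as the flask asked about

1. the Q standing at 2.5 min, as a percentage of the X charged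
2. the change that raises the amount of Q at 2.5 min, in percent of the X charged most ("none" if none brings more than 2 percentage points) (Sunday's / Thursday's / none)
3. amount of Q at 2.5 min, in percent of the X charged, after Thursday's

Start with the amount of D. Autumn and noon at 90.0 s give 0.629: this is the D-slope, the change in ln of Q at a fixed time per change in ln of the D charged, the apparent order in D. So 0.400 M of D lifts the autumn 20.7% to 26.5%.

Next comes the time. The same kind of slope, now against ln of time and taken over noon's last stretch, which runs through about the Q this flask will pass, is 0.735, so I expect 38.6% at 2.5 min.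

Last comes the transfer coefficient. By my reckoning, if Sunday's halves the delay, it gains 0.74 percentage points, whereas Thursday's doubling of D gains 21 points, which is more, and reaches 59.7%.

The forecast, built on “reversal or product inhibition”, says 35%, Thursday's and 50%, below my two figures.

The flask gives 36.7%; Thursday's wins, adding 16 points to reach 52.9%, while Sunday's adds 3.3 points, above my figure.

    2 L → E (k = 0.170 L mol⁻¹ s⁻¹)
    L + Q → G (k = 0.00750 L mol⁻¹ s⁻¹)
    L ⇌ D, rate k3*([L] - [D]/K3) per volume of the first phase (partition coefficient = 0.680, kL = 0.00420 s⁻¹)
    X + L → Q (k = 0.0750 L mol⁻¹ s⁻¹)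
    L → Z (k = 0.0200 s⁻¹)

At the autumn time, the amount of D alone gives 27.1%, where the D-slope gave 26.5%. On Thursday's flask the D-slope takes 36.7% to 56.8%, above the 52.9% that flask gives, whose own slope is 0.527. At 2.50 min in this flask, L turns into Z 2.1 times as fast as it turns with X into Q. L stands then at 0.0261 M, and it is made at 0.791 of the rate at which it is removed.

The numbers in the tables stem from a simulated flask for an exercise; the scatter is artificial.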